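Early in the red flask, at 1.25 d, side product B already stands at 79.0% and side product A at 17.6%. After that B reads between 77.2% and 79.5% with no steady rise, while A climbs to 21.6% at 4.00 d and 5.00 d.

| flask | substrate | remark | time |
|---|---|---|---|
| red | 20 mM | the very flask that is asked about, followed so far |  |
| flask | 20 mM |  | 10 d |

- red (time / d: side product B / %, side product A / %, target / %): 1.25: 79.0, 17.6, 0.9; 2.50: 78.8, 19.9, 0.4; 4.00: 79.5, 21.6, 0; 5.00: 77.2, 21.6, 0.7

(scatter of a reading: 0.5 percentage points)

- percentages count the substrate that a species holds: one side product B counts as two

- the side product B standing at 10 d, as a percentage of the substrate charged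
- the side product A standing at 10 d, as a percentage of the substrate charged

I suppose that substrate first turns into a short-lived form. That form either goes on by itself to A or meets a second substrate to give B, a pseudo-first-order route whose rate grows with the substrate concentration c. With the form held steady, the share of substrate passing to A is K/(K + c), where K is the concentration at which both routes take equal shares. Integrating from the charge C down to zero gives the final share of A: f = ln(1 + x)/x, with x = C/K.

Setting f to the reading gives 11.8 for x, the charge counted in crossover concentrations, so K reads 1.70 mM. Time is not in x. I commit to 21.6% A and 78.4% B at 10 d. The B readings did not enter this reckoning. They average 78.6% in the red flask, 0.23 percentage points from my B, and a reading scatters by 0.5 points, so A and B together close the balance there. Whether one number is enough needs a second charge.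

The forecast gives 78.3% B (76% to 79.3%) and 21.7% A (20.8% to 24%) at 10 d, on the ground that at the last readings “everything looks finished”. The flask gives 78.8% B and 21.2% A.

    substrate → intermediate (k = 1.22 × 10⁻⁴ s⁻¹)
    intermediate ⇌ target (K = 1.60, k = 5.63 × 10⁻⁴ s⁻¹)
    intermediate ⇌ isomer of the product (K = 4.10, k = 2.16 × 10⁻⁴ s⁻¹)
    intermediate → side product A (k = 1.23 × 10⁻⁴ s⁻¹)
    substrate + intermediate → side product B (k = 0.150 M⁻¹ s⁻¹)
    substrate ⇌ dormant form (K = 0.340, k = 2.28 × 10⁻⁵ s⁻¹)

Tenfold time leaves B in the flask where it stands. I carry x = 11.8 over to a second charge. The neighbour flask is the same but for its charge of 12 mM of substrate. With the same K its x is 7.06, and the formula gives 29.5% A. That neighbour flask gives 70.4% B and 29.6% A.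

The numbers in the tables are simulated with made-up constants; the scatter is artificial.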